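D lost is G gained, so in this closed flask the two sum to the charge: the last oak reading shows 37% G and 63% D, within the scatter.

the same everywhere: Z 1 mol%
- oak: D 0.0028 M; run made earlier
- birch: D 0.0044 M; run made earlier
- Friday's: D 0.0020 M; time 2.5 min
- Sunday's: D 0.0020 M; time 8.0 min

| run | time / s | G / % | D / % |
|---|---|---|---|
| oak | 20.0 | 3 | 97 |
| oak | 40.0 | 2 | 93 |
| oak | 60.0 | 15 | 87 |
| oak | 80.0 | 17 | 81 |
| oak | 90.0 | 23 | 77 |
| oak | 120 | 37 | 63 |
| birch | 10.0 | 0 | 99 |
| birch | 25.0 | 3 | 96 |
| birch | 40.0 | 9 | 92 |
| birch | 60.0 | 16 | 81 |
| birch | 90.0 | 35 | 68 |
| birch | 120 | 47 | 51 |

(scatter of a reading: 1.5 percentage points)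

- the average divides the monomer in chains by the number of chains begun, living and dead together
- on the list of suspects stand: D + L -> J + G; D + J -> G + J; Z <-> L
- the earlier runs do not show the number of chains; that part of a forecast is a guess

1. which of the two ends with the longer chains by the average number of monomer units in a chain (chains begun, living or dead) ("neither" if they lie within 10%) (Friday's / Sunday's / neither)
2. average number of monomer units in a chain (chains begun, living or dead) at the end, Friday's
3. average number of monomer units in a chain (chains begun, living or dead) at the end, Sunday's

On the suspects' list, a chain begins when D meets L, and L comes from Z. So one Z can begin one chain. Use the statistical case as your zero: suppose each Z has begun a chain and each D sits in one. The length is then D charged over Z charged, 100, the full-count length (the usual monomer-to-initiator ratio), written N.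

Friday's and Sunday's may stand off that zero. Let x be the fraction of D in G and f the fraction of charged Z that has begun a chain. The average length is then N times x over f.

Friday's and Sunday's share the loading, so they share N. Oak and birch tell you about x, but they do not show f. Friday's is more dilute than oak but runs longer. So my own reckoning takes x near oak's last 37%. With f at one, that gives 37.0, and a lower f lengthens it. Sunday's runs longer, so I take x and f both near one, and a length near N.

The forecast says Sunday's, with 44 and 90, and adds: “The chain count is a guess”.

The simulation gives Sunday's, with 46.8 for Friday's and 91.5 for Sunday's.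

    D + L → J + G (k = 440 M⁻¹ s⁻¹)
    D + J → G + J, rate k2*[J]*[D] (k = 310 M⁻¹ s⁻¹)
    Z ⇌ L (K = 0.550, k = 0.00930 s⁻¹)

The difference in time is the main reason for the gap between the two lengths: Sunday's stands at 91.5, and with that difference in time taken away it stands at 46.8. In Friday's, at 2.50 min, G is 34.7% and J is 1.48 × 10⁻⁵ M, so f is 0.740 and N x/f returns 46.9. A flask like Sunday's with 2.5 mol% of Z has N of 40.0, G of 99.7% and f of 0.946, so its chains stand above N, at 42.1.

The numbers in the tables come from a simulation with made-up constants, noise included.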